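**Retrosynthetic overview**
- The C8–prenyl bond is traced back by an aromatic Claisen rearrangement to the 7-O-(1,1-dimethylallyl) ether; C6 carries OMe, so only C8 can accept the allyl group.
- Key disconnection: the aryl O–C(CH3)2 bond of that ether, made from the 7-hydroxyisoflavone (cladrastin) and isoprene by a new palladium-hydride hydrophenoxylation.
- Pyranone ring C: O1–C2 closure of a 2'-hydroxy-α-(aminomethylene)deoxybenzoin, with C2 supplied by DMF.
- Deoxybenzoin: Friedel–Crafts acylation of 4-methoxyresorcinol with homoveratric acid.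
- Ring order: rings A and B are bought; ring C is the only ring formed (step 1).

Assumption: the target has no stereocentre or other stereogenic element, so no stereocontrol is needed, and 4-methoxyresorcinol is taken as a catalogue compound.

**Route**

Step 1
Reactants: 1 4-methoxybenzene-1,3-diol (4-methoxyresorcinol); 2 (3,4-dimethoxyphenyl)acetic acid (homoveratric acid)
Product: 5 3-(3,4-dimethoxyphenyl)-7-hydroxy-6-methoxy-4H-chromen-4-one (cladrastin), via deoxybenzoin 3 (not isolated), via enaminone 4 (not isolated)
Conditions: BF3·OEt2 (neat, as solvent), 85 °C, 2 h; then DMF, MsCl, 50 to 90 °C, 2 h; then ice-water, filter, recrystallise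
Reagents that add atoms: N,N-dimethylformamide, CN(C)C=O
Why: Friedel–Crafts (Nencki-type) acylation occurs at the one position of 1 that is ortho to one hydroxyl and para to the other, and the BF3-activated ketone is then C-formylated at its methylene by the DMF/MsCl Vilsmeier-type iminium, after which the 2'-OH closes ring C by O–C2 addition to the enaminone and dimethylamine departs, leaving the para-hydroxyl as the free 7-OH.

Step 2
Reactants: 5 3-(3,4-dimethoxyphenyl)-7-hydroxy-6-methoxy-4H-chromen-4-one; 6 isoprene (2-methylbuta-1,3-diene)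
Product: 7 3-(3,4-dimethoxyphenyl)-6-methoxy-7-[(2-methylbut-3-en-2-yl)oxy]-4H-chromen-4-one
Conditions: Pd2(dba)3 (tris(dibenzylideneacetone)dipalladium, 2.5 mol %), Xantphos (6 mol %), THF–isoprene 4:1 (isoprene in excess as co-solvent), 25–35 °C, sealed tube, stopped as soon as 5 is consumed; filtered through basic Al2O3
Reagents that add atoms: none
Why: Proposed new method: the acidic 7-OH (a vinylogous carboxylic acid) protonates the zerovalent palladium–Xantphos complex to a palladium hydride, which adds to isoprene with H delivered to C1 to give the cationic 1,1-dimethylallyl-palladium/phenoxide ion pair, and this is the ion pair from which phenoxides are known to attack the tertiary terminus under kinetic control in palladium-catalysed O-(1,1-dimethylallyl)ation with tertiary allylic carbonates, so the tertiary ether 7 should form at low temperature while the chelating wide-bite-angle ligand suppresses two-diene telomerisation; the closest known reaction types are palladium-hydride hydroamination and hydroalkoxylation of 1,3-dienes and Tsuji–Trost O-reverse-prenylation.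

Step 3
Reactants: 7 3-(3,4-dimethoxyphenyl)-6-methoxy-7-[(2-methylbut-3-en-2-yl)oxy]-4H-chromen-4-one
Product: 8 3-(3,4-dimethoxyphenyl)-7-hydroxy-6-methoxy-8-(3-methylbut-2-en-1-yl)-4H-chromen-4-one (target)
Conditions: Eu(fod)3 (fod = 6,6,7,7,8,8,8-heptafluoro-2,2-dimethyl-3,5-octanedionate; 10 mol %), NaHCO3, PhCl, 85 °C, 12 h
Reagents that add atoms: none
Why: Aromatic Claisen ([3,3]-sigmatropic) rearrangement of the 1,1-dimethylallyl aryl ether delivers the allyl terminus to C8 with allylic transposition, giving the linear prenyl group, because C6 is blocked by OMe and only the C8 dienone can re-aromatise; the gem-dimethyl group and the europium Lewis acid lower the temperature needed, and no stereocentre is formed.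

**Compound list**
1 | 4-methoxybenzene-1,3-diol (4-methoxyresorcinol) | COc1ccc(O)cc1O | starting material
2 | (3,4-dimethoxyphenyl)acetic acid (homoveratric acid) | COc1ccc(CC(=O)O)cc1OC | starting material
3 | 1-(2,4-dihydroxy-5-methoxyphenyl)-2-(3,4-dimethoxyphenyl)ethan-1-one (deoxybenzoin) | COc1ccc(CC(=O)c2cc(OC)c(O)cc2O)cc1OC | intermediate
4 | 1-(2,4-dihydroxy-5-methoxyphenyl)-2-(3,4-dimethoxyphenyl)-3-(dimethylamino)prop-2-en-1-one (enaminone; interconverting E/Z forms, geometry not defined) | COc1ccc(C(=CN(C)C)C(=O)c2cc(OC)c(O)cc2O)cc1OC | intermediate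
5 | 3-(3,4-dimethoxyphenyl)-7-hydroxy-6-methoxy-4H-chromen-4-one (cladrastin) | COc1ccc(-c2coc3cc(O)c(OC)cc3c2=O)cc1OC | intermediate
6 | isoprene (2-methylbuta-1,3-diene) | C=CC(C)=C | starting material
7 | 3-(3,4-dimethoxyphenyl)-6-methoxy-7-[(2-methylbut-3-en-2-yl)oxy]-4H-chromen-4-one | COc1ccc(-c2coc3cc(OC(C)(C)C=C)c(OC)cc3c2=O)cc1OC | intermediate
8 | 3-(3,4-dimethoxyphenyl)-7-hydroxy-6-methoxy-8-(3-methylbut-2-en-1-yl)-4H-chromen-4-one | COc1ccc(-c2coc3c(CC=C(C)C)c(O)c(OC)cc3c2=O)cc1OC | target

**Totals**
Total step count: 3. Longest linear sequence: 3 (1 → 5 → 7 → 8).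

**Steps most likely to fail**

Step 2 (the proposed new step). The palladium hydride may add to isoprene the other way round, the tertiary ether may equilibrate to the linear O-prenyl ether, or telomerisation may compete. The fallback uses known chemistry and sets out from 5. O-Alkylation with 3-chloro-3-methylbut-1-yne (K2CO3, KI, CuI 5 mol %, acetone, 60 °C) gives 3-(3,4-dimethoxyphenyl)-6-methoxy-7-[(2-methylbut-3-yn-2-yl)oxy]-4H-chromen-4-one F1. Semi-hydrogenation of the alkyne (H2 1 atm, Pd/CaCO3 poisoned with Pb(OAc)2, quinoline, EtOAc, rt) then comes back to the route at 7.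

Step 3. The Lewis acid may ionise the tertiary allyl ether back to 5, or the ortho-prenyl phenol may cyclise onto the 7-OH to a dimethylchromane. The fallback abandons the sigmatropic relay and sets out from 5. Iodination ortho to the 7-OH (NIS, DMF, 0 °C to rt; C6 is blocked) gives 3-(3,4-dimethoxyphenyl)-7-hydroxy-8-iodo-6-methoxy-4H-chromen-4-one F2. Stille coupling with tributyl(3-methylbut-2-en-1-yl)stannane (Pd(PPh3)4, DMF, 90 °C) then comes back to the route at 8.

Step 1. The one-pot acylation/cyclisation may stall at the acylation or give material that is hard to purify. The fallback sets out from 1 and separates the two events. Houben–Hoesch condensation of 1 with (3,4-dimethoxyphenyl)acetonitrile (ZnCl2, HCl gas, Et2O, 0 °C) gives 1-(2,4-dihydroxy-5-methoxyphenyl)-2-(3,4-dimethoxyphenyl)ethan-1-iminium chloride F3. Hydrolysis (H2O, reflux) gives isolated 3, and N,N-dimethylformamide dimethyl acetal (THF, 60 °C) closes ring C through 4, coming back to the route at 5.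

**Further compounds**
F1 | step 2 | 3-(3,4-dimethoxyphenyl)-6-methoxy-7-[(2-methylbut-3-yn-2-yl)oxy]-4H-chromen-4-one | COc1ccc(-c2coc3cc(OC(C)(C)C#C)c(OC)cc3c2=O)cc1OC
F2 | step 3 | 3-(3,4-dimethoxyphenyl)-7-hydroxy-8-iodo-6-methoxy-4H-chromen-4-one | COc1ccc(-c2coc3c(I)c(O)c(OC)cc3c2=O)cc1OC
F3 | step 1 | 1-(2,4-dihydroxy-5-methoxyphenyl)-2-(3,4-dimethoxyphenyl)ethan-1-iminium chloride | COc1ccc(CC(=[NH2+])c2cc(OC)c(O)cc2O)cc1OC.[Cl-]
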